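## Retrosynthetic overview

1. Unit 1 is the flavone whose ring B (C1'–C6') bears the 4'-OH, and unit 2 (double primes, anisyl ring triple primes) is tied by C8'' to C3'. The plan rests on ring A of unit 1 (C4a, C5, C6, C7, C8, C8a). It carries oxygen on C5, C7 and C8a, the acyl carbon C4 on C4a, and the C7 methoxy group para to C4a. This is the Claisen fold of a 3,5,7-trioxoacyl chain, and it makes the derived aryl ketone symmetric.
2. The target is traced back to its 4'-O-benzyl 5''-O-methyl ether, cleaved in one BCl3 step.
3. Key disconnection: C4a–C5 (ring A) and O1–C2 (ring C) of unit 1 are cut, leading to a 6-(4-aryl-2-oxobut-3-ynyl)-4-methoxy-2-pyranone. Pyranone atoms C2 to C6 are C5, C6, C7, C8 and C8a in masked form.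
4. The ynone comes from a C4–C4a aldol of an arylpropynal with lithiated 4-methoxy-6-methyl-2-pyranone, followed by oxidation. The propynal comes from a Sonogashira coupling (C1'–C2) on an aryl bromide. The C3'–C8'' bond comes from a Suzuki coupling of 8-iodo-4',5,7-trimethoxyflavone.
5. Ring order: the three rings of unit 2 and ring B are bought; the pyranone is opened, then ring A closes, then ring C of unit 1.

Key step: step 7

Remark: the C3'–C8'' biaryl axis bears no stereodescriptor in the target, so its configuration is not controlled. Compound 10 is carried as the racemate, and its only stereocentre is erased in step 6.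

## Route

Step 1
Reactants: 1 4',5,7-trimethoxyflavone
Product: 2 8-iodo-4',5,7-trimethoxyflavone
Conditions: I2 (1.05 equiv), CF3CO2Ag (1.1 equiv), CH2Cl2, 0 °C to rt, dark
Reagents that add atoms: iodine, II
Why: Silver-assisted electrophilic aromatic iodination, for which C8 (ortho to O1 and the 7-methoxy group, para to the 5-methoxy group) is the known site in fully O-methylated 5,7-dioxygenated flavones, while C6 sits between two methoxy groups and C3 and the anisyl ring are less electron-rich.

Step 2
Reactants: 2 8-iodo-4',5,7-trimethoxyflavone; 3 2-benzyloxy-5-bromophenylboronic acid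
Product: 4 8-(2-benzyloxy-5-bromophenyl)-4',5,7-trimethoxyflavone
Conditions: Pd(PPh3)4 (5 mol %), 2 M aq Na2CO3, DME, 75 °C, 3 added in portions
Reagents that add atoms: none
Why: Suzuki–Miyaura coupling in which zerovalent palladium carrying PPh3 inserts into the C–I bond much faster than into the donor-substituted C–Br bond para to the benzyloxy group, so the bromide should be kept for step 3 and portionwise addition of 3 should hold its self-coupling down.

Step 3
Reactants: 4 8-(2-benzyloxy-5-bromophenyl)-4',5,7-trimethoxyflavone; 5 propargyl alcohol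
Product: 6 8-[2-benzyloxy-5-(3-hydroxyprop-1-ynyl)phenyl]-4',5,7-trimethoxyflavone
Conditions: PdCl2(PhCN)2 (3 mol %), [HP(t-Bu)3]BF4 (6 mol %), CuI (3 mol %), i-Pr2NH, dioxane, rt to 45 °C
Reagents that add atoms: none
Why: Sonogashira coupling in which the bulky, electron-rich P(t-Bu)3 permits oxidative addition into the electron-rich aryl bromide at mild temperature, and the flavone, the aryl ethers and the free primary alcohol are inert under these conditions.

Step 4
Reactants: 6 8-[2-benzyloxy-5-(3-hydroxyprop-1-ynyl)phenyl]-4',5,7-trimethoxyflavone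
Product: 7 3-[4-benzyloxy-3-(4',5,7-trimethoxyflavon-8-yl)phenyl]prop-2-ynal
Conditions: activated MnO2 (15 equiv), CH2Cl2, rt
Reagents that add atoms: none
Why: MnO2 oxidation of a propargylic alcohol, which is selective for the activated primary carbinol, stops at the aldehyde and is neutral enough to leave every other group untouched.

Step 5
Reactants: 8 4-methoxy-6-methyl-2H-pyran-2-one; 7 3-[4-benzyloxy-3-(4',5,7-trimethoxyflavon-8-yl)phenyl]prop-2-ynal
Product: 10 racemic 6-{4-[4-benzyloxy-3-(4',5,7-trimethoxyflavon-8-yl)phenyl]-2-hydroxybut-3-ynyl}-4-methoxy-2H-pyran-2-one, via 6-lithiomethyl-4-methoxy-2-pyranone 9 (not isolated)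
Conditions: 8 (1.3 equiv), LiHMDS (1.2 equiv), THF, −78 °C; then 7 in THF, −78 °C; AcOH quench at −78 °C
Reagents that add atoms: none
Why: Vinylogous aldol addition in which the moderately strong amide base gives the thermodynamically preferred extended enolate at the 6-methyl group rather than the C3 ring anion, the aldehyde is far more electrophilic than the chromone carbonyl, and the new carbinol centre forms without control because it is removed in step 6.

Step 6
Reactants: 10 racemic 6-{4-[4-benzyloxy-3-(4',5,7-trimethoxyflavon-8-yl)phenyl]-2-hydroxybut-3-ynyl}-4-methoxy-2H-pyran-2-one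
Product: 11 6-{4-[4-benzyloxy-3-(4',5,7-trimethoxyflavon-8-yl)phenyl]-2-oxobut-3-ynyl}-4-methoxy-2H-pyran-2-one
Conditions: activated MnO2 (20 equiv), CH2Cl2, rt
Reagents that add atoms: none
Why: MnO2 oxidation of a secondary propargylic alcohol to the ynone under neutral heterogeneous conditions, which should avoid both loss of water to the dienyne and enolate chemistry at the acidic C4a methylene.

Step 7
Reactants: 11 6-{4-[4-benzyloxy-3-(4',5,7-trimethoxyflavon-8-yl)phenyl]-2-oxobut-3-ynyl}-4-methoxy-2H-pyran-2-one
Product: 14 4'-O-benzyl-5''-O-methylheveaflavone, via open-chain enol ether keto ester 12 (not isolated), via 2,6-dihydroxy-4-methoxyphenyl ynone 13 (not isolated)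
Conditions: NaOMe (4 equiv, water-free), MeOH–THF 2:1, 0 to 55 °C; then HCl in MeOH to pH 2, 40 °C
Reagents that add atoms: none
Why: Proposed new method: methoxide adds to the lactone carbonyl of 11 (future C5) and expels the C8a enolate, which gives ester 12 with the ester and the chain still cis on the C6=C7 enol ether; the C4a methylene between the C8a and C4 carbonyls is the most acidic carbon, its enolate attacks the ester in a 6-exo-trig Claisen (Dieckmann-type) condensation that forms C4a–C5, and loss of methoxide followed by enolisation makes ring A of 13 aromatic. One of the two equivalent phenoxides of 13 then adds to the alkyne terminus C2 in a 6-endo-dig oxa-Michael closure that forms O1–C2 and ring C, and protonation of the allenolate gives 14. The closest known reaction types are the alkoxide-induced recyclisation of 6-(2-oxoalkyl)-4-methoxy-2-pyranones to 2,6-dihydroxy-4-methoxyphenyl ketones and the base-mediated cyclisation of 2-hydroxyaryl ynones to flavones, which have not been run in one flask on an alkynyl ketone side chain. The first selectivity needed is Claisen over aldol folding, and it is secured because water-free methoxide leaves C5 as an ester and not as an inert carboxylate, because C6 is a vinylic CH of the enol ether, and because in strong alkoxide the C8a and C4 carbonyls are held as a β-diketonate, so that the ester is the only electrophile left. The second is 6-endo over 5-exo closure, secured by the Michael polarisation of the ynone and by the 4-benzyloxy donor, which disfavours the benzylic vinyl anion of the 5-exo path; if methoxide adds to the triple bond first, or if the C8a enolate oxygen closes on C2 before ring A forms, the same O1–C2 bond results, and the acidic finish closes any remaining β-methoxy enone. No regiochemical question arises in ring C because the aryl ketone of 13 is symmetric, no stereocentre is formed, and unit 2 is safe because its 5''-O-methyl group leaves only O1'' to re-close ring C of unit 2 should methoxide open it reversibly.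

Step 8
Reactants: 14 4'-O-benzyl-5''-O-methylheveaflavone
Product: 15 heveaflavone
Conditions: BCl3 (1 M in CH2Cl2, 6 equiv), pentamethylbenzene (5 equiv), CH2Cl2, −78 to 0 °C; then MeOH, aq HCl work-up
Reagents that add atoms: none
Why: Chelation-directed Lewis acid ether cleavage in which BCl3 bound to the C4'' carbonyl removes only the peri 5''-methyl ether through a six-membered chelate and also cleaves the benzyl ether (the benzyl cation is trapped by pentamethylbenzene), while the non-chelated methyl ethers at C7, C7'' and C4''' are stable to BCl3 at or below 0 °C.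

## Compound list

1 | 4',5,7-trimethoxyflavone | COc1ccc(-c2cc(=O)c3c(OC)cc(OC)cc3o2)cc1 | starting material
2 | 8-iodo-4',5,7-trimethoxyflavone | COc1ccc(-c2cc(=O)c3c(OC)cc(OC)c(I)c3o2)cc1 | intermediate
3 | 2-benzyloxy-5-bromophenylboronic acid | OB(O)c1cc(Br)ccc1OCc1ccccc1 | starting material
4 | 8-(2-benzyloxy-5-bromophenyl)-4',5,7-trimethoxyflavone | COc1ccc(-c2cc(=O)c3c(OC)cc(OC)c(-c4cc(Br)ccc4OCc4ccccc4)c3o2)cc1 | intermediate
5 | propargyl alcohol | C#CCO | starting material
6 | 8-[2-benzyloxy-5-(3-hydroxyprop-1-ynyl)phenyl]-4',5,7-trimethoxyflavone | COc1ccc(-c2cc(=O)c3c(OC)cc(OC)c(-c4cc(C#CCO)ccc4OCc4ccccc4)c3o2)cc1 | intermediate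
7 | 3-[4-benzyloxy-3-(4',5,7-trimethoxyflavon-8-yl)phenyl]prop-2-ynal | COc1ccc(-c2cc(=O)c3c(OC)cc(OC)c(-c4cc(C#CC=O)ccc4OCc4ccccc4)c3o2)cc1 | intermediate
8 | 4-methoxy-6-methyl-2H-pyran-2-one | COc1cc(C)oc(=O)c1 | starting material
9 | 6-lithiomethyl-4-methoxy-2H-pyran-2-one (not isolated) | [Li]Cc1cc(OC)cc(=O)o1 | intermediate
10 | racemic 6-{4-[4-benzyloxy-3-(4',5,7-trimethoxyflavon-8-yl)phenyl]-2-hydroxybut-3-ynyl}-4-methoxy-2H-pyran-2-one | COc1cc(CC(O)C#Cc2ccc(OCc3ccccc3)c(-c3c(OC)cc(OC)c4c(=O)cc(-c5ccc(OC)cc5)oc34)c2)oc(=O)c1 | intermediate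
11 | 6-{4-[4-benzyloxy-3-(4',5,7-trimethoxyflavon-8-yl)phenyl]-2-oxobut-3-ynyl}-4-methoxy-2H-pyran-2-one | COc1cc(CC(=O)C#Cc2ccc(OCc3ccccc3)c(-c3c(OC)cc(OC)c4c(=O)cc(-c5ccc(OC)cc5)oc34)c2)oc(=O)c1 | intermediate
12 | methyl (2E)-9-[4-benzyloxy-3-(4',5,7-trimethoxyflavon-8-yl)phenyl]-3-methoxy-5,7-dioxonon-2-en-8-ynoate (not isolated) | COC(=O)/C=C(/OC)CC(=O)CC(=O)C#Cc1ccc(OCc2ccccc2)c(-c2c(OC)cc(OC)c3c(=O)cc(-c4ccc(OC)cc4)oc23)c1 | intermediate
13 | 3-[4-benzyloxy-3-(4',5,7-trimethoxyflavon-8-yl)phenyl]-1-(2,6-dihydroxy-4-methoxyphenyl)prop-2-yn-1-one (not isolated) | COc1cc(O)c(C(=O)C#Cc2ccc(OCc3ccccc3)c(-c3c(OC)cc(OC)c4c(=O)cc(-c5ccc(OC)cc5)oc34)c2)c(O)c1 | intermediate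
14 | 4'-O-benzyl-5''-O-methylheveaflavone | COc1ccc(-c2cc(=O)c3c(OC)cc(OC)c(-c4cc(-c5cc(=O)c6c(O)cc(OC)cc6o5)ccc4OCc4ccccc4)c3o2)cc1 | intermediate
15 | heveaflavone | COc1ccc(-c2cc(=O)c3c(O)cc(OC)c(-c4cc(-c5cc(=O)c6c(O)cc(OC)cc6o5)ccc4O)c3o2)cc1 | target

## Step count and risks

Total step count: 8.
Longest linear sequence: 8 steps (1, 2, 4, 6, 7, 10, 11, 14, 15).

**Step 7 (key step).**
- The opened chain may fold in the aldol sense on to the C4 carbonyl.
- The phenoxide may close 5-exo on the alkyne carbon next to the carbonyl.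
- A carbon Michael closure from C8 on to C2 may compete.
- Alkoxide may consume the ynone before the pyranone opens.

The fallback buys ring A instead of folding it. It sets out from bromide 4.
- Palladium-catalysed reductive carbonylation (Pd(OAc)2, di(1-adamantyl)-n-butylphosphine, TMEDA, CO/H2 1:1, toluene, 100 °C) would give 4-benzyloxy-3-(4',5,7-trimethoxyflavon-8-yl)benzaldehyde F1.
- Claisen–Schmidt condensation with commercial 2'-hydroxy-4',6'-dimethoxyacetophenone (KOH, EtOH–THF, rt) would give (E)-3-[4-benzyloxy-3-(4',5,7-trimethoxyflavon-8-yl)phenyl]-1-(2-hydroxy-4,6-dimethoxyphenyl)prop-2-en-1-one F2.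
- Catalytic I2 in DMSO at 120 °C would close and dehydrogenate it to 4'-O-benzyl-5,5''-di-O-methylheveaflavone F3.
- The conditions of step 8 would then cleave both chelated 5-methyl ethers and the benzyl ether, and the route is rejoined at target 15.

**Step 2.** Oxidative addition into the C–Br bond of 3 or of 4 may compete with insertion into the hindered, electron-rich C8–I bond and cause oligomerisation. Slow coupling also leaves time for protodeboronation of 3.

The fallback uses a handle that the Suzuki catalyst cannot touch. It sets out from iodide 2.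
- Coupling with commercial 2-benzyloxy-5-chlorophenylboronic acid (PdCl2(dppf), K3PO4, dioxane–H2O, 90 °C) would give 8-(2-benzyloxy-5-chlorophenyl)-4',5,7-trimethoxyflavone F4.
- The chloride is then activated in a copper-free Sonogashira coupling with 5 (PdCl2(MeCN)2, XPhos, Cs2CO3, MeCN, 85 °C), and the route is rejoined at 6.

**Step 5.**
- Ring metalation at C3 of the pyranone may compete with metalation of the methyl group.
- Conjugate addition to the ynal may compete with carbonyl addition.
- Compound 7 may be poorly soluble at −78 °C.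
- The adduct may lose water.

The fallback moves the aldol to a small aldehyde and joins the halves by cross-coupling. It sets out from 8 and 4.
- Lithiated 8 (LiHMDS, THF, −78 °C) would add to commercial 3-(trimethylsilyl)propynal, whose silyl group blocks conjugate attack, and give racemic 6-[2-hydroxy-4-(trimethylsilyl)but-3-ynyl]-4-methoxy-2H-pyran-2-one F5.
- TBAF buffered with AcOH (THF, 0 °C) would give racemic 6-(2-hydroxybut-3-ynyl)-4-methoxy-2H-pyran-2-one F6.
- Sonogashira coupling of F6 with bromide 4 (PdCl2(PPh3)2, CuI, Et3N, DMF, 70 °C) rejoins the route at 10 and bypasses 6 and 7.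

## Further compounds

F1 | step 7 | 4-benzyloxy-3-(4',5,7-trimethoxyflavon-8-yl)benzaldehyde | COc1ccc(-c2cc(=O)c3c(OC)cc(OC)c(-c4cc(C=O)ccc4OCc4ccccc4)c3o2)cc1
F2 | step 7 | (E)-3-[4-benzyloxy-3-(4',5,7-trimethoxyflavon-8-yl)phenyl]-1-(2-hydroxy-4,6-dimethoxyphenyl)prop-2-en-1-one | COc1cc(O)c(C(=O)/C=C/c2ccc(OCc3ccccc3)c(-c3c(OC)cc(OC)c4c(=O)cc(-c5ccc(OC)cc5)oc34)c2)c(OC)c1
F3 | step 7 | 4'-O-benzyl-5,5''-di-O-methylheveaflavone | COc1ccc(-c2cc(=O)c3c(OC)cc(OC)c(-c4cc(-c5cc(=O)c6c(OC)cc(OC)cc6o5)ccc4OCc4ccccc4)c3o2)cc1
F4 | step 2 | 8-(2-benzyloxy-5-chlorophenyl)-4',5,7-trimethoxyflavone | COc1ccc(-c2cc(=O)c3c(OC)cc(OC)c(-c4cc(Cl)ccc4OCc4ccccc4)c3o2)cc1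
F5 | step 5 | racemic 6-[2-hydroxy-4-(trimethylsilyl)but-3-ynyl]-4-methoxy-2H-pyran-2-one | COc1cc(CC(O)C#C[Si](C)(C)C)oc(=O)c1
F6 | step 5 | racemic 6-(2-hydroxybut-3-ynyl)-4-methoxy-2H-pyran-2-one | COc1cc(CC(O)C#C)oc(=O)c1
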